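**Plan**

- Retrosynthesis: the two benzyl ethers are removed last. The pyranone ring of the flavonol is cut at C4–C4a and O1–C2, leaving phloroglucinol and an α-benzyloxy aroylacetate. That keto ester is cut at its ketone–CH(OBn) bond into a chroman-6-carbonyl chloride and ethyl benzyloxyacetate. The chromanol is traced through its 3,4-epoxide to a 2,2-dimethylchromene ester, which is cut at O–CMe2 and C4–C4a into methyl 4-hydroxybenzoate and 3-chloro-3-methylbut-1-yne.
- Forward order: the dimethylpyran ring of the B-ring unit is built first (propargyl ether, Claisen rearrangement and electrocyclisation), then the C3 carbinol, then the keto ester chain. The pyranone ring is closed last, onto an A ring that is bought complete.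
- Enabling feature: ring A (C4a, C5, C6, C7, C8, C8a) carries oxygen at C5, C7 and C8a (O1), so it is phloroglucinol. Its three CH carbons are equivalent and each lies between two hydroxyls, so acylation at the future C4a has no regiochemical alternative, an ortho hydroxyl is always in place to become O1, and the 5- and 7-OH need no protection.
- Stereochemistry: the only stereocentre, chroman C3 (R), comes from Jacobsen epoxidation of the chromene with the (R,R)-Mn(salen) catalyst. Hydrogenolysis then breaks only the benzylic C4–O bond, and C3 is carried untouched as its benzyl ether to the end.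

Key step: step 8

Assumption: the (R,R)-Mn(salen) catalyst is taken to deliver the (3R,4R)-epoxide, as it does with other 2,2-dimethylchromenes bearing an acceptor at C6; keto ester 15 is used as a mixture of epimers at its α-carbon, which becomes sp2 in step 8.

**Route**

Step 1
Reactants: 1 methyl 4-hydroxybenzoate; 2 3-chloro-3-methylbut-1-yne
Product: 3 methyl 4-[(2-methylbut-3-yn-2-yl)oxy]benzoate
Conditions: K2CO3, KI (cat.), CuI (cat.), acetone, reflux
Reagents that add atoms: none
Why: Copper-assisted Williamson-type O-alkylation of the phenoxide by the tertiary propargylic chloride is the standard entry to aryl 1,1-dimethylpropargyl ethers, and the ester-bearing phenol is acidic enough for carbonate.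

Step 2
Reactants: 3 methyl 4-[(2-methylbut-3-yn-2-yl)oxy]benzoate
Product: 7 methyl 2,2-dimethyl-2H-chromene-6-carboxylate, via allenyl cyclohexadienone 4 (not isolated), via ortho-allenylphenol 5 (not isolated), via ortho-quinone methide 6 (not isolated)
Conditions: PhNEt2, 190 °C
Reagents that add atoms: none
Why: Aromatic propargyl Claisen rearrangement, in which the [3,3] shift to either of the two equivalent ortho carbons gives dienone 4, enolisation gives phenol 5, and a 1,5-hydrogen shift to quinone methide 6 followed by oxa-6π electrocyclisation should close the 2,2-dimethyl-2H-pyran ring.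

Step 3
Reactants: 7 methyl 2,2-dimethyl-2H-chromene-6-carboxylate
Product: 8 methyl (3R,4R)-3,4-epoxy-2,2-dimethylchroman-6-carboxylate (cis-fused oxirane)
Conditions: (R,R)-Jacobsen Mn(salen)Cl (4 mol%), 4-phenylpyridine N-oxide (cat.), aq. NaOCl (pH 11.3), CH2Cl2, 0 °C
Reagents that add atoms: sodium hypochlorite, [Na+].[O-]Cl
Why: Jacobsen–Katsuki epoxidation, for which cis-disubstituted aryl-conjugated olefins of the 2,2-dimethylchromene class are among the best substrates; the C2-symmetric (R,R)-salen ligand fixes the face of oxo transfer and so sets C3 and C4 together as R,R.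

Step 4
Reactants: 8 methyl (3R,4R)-3,4-epoxy-2,2-dimethylchroman-6-carboxylate
Product: 9 methyl (3R)-3-hydroxy-2,2-dimethylchroman-6-carboxylate
Conditions: H2 (1 atm), 10% Pd/C, EtOAc, rt
Reagents that add atoms: none
Why: Catalytic hydrogenolysis of a benzylic epoxide cleaves only the C4–O bond, so the C3–O bond and the configuration set in step 3 are retained and the carbinol should be 3R, while the aryl ester is inert.

Step 5
Reactants: 9 methyl (3R)-3-hydroxy-2,2-dimethylchroman-6-carboxylate
Product: 10 methyl (3R)-3-(benzyloxy)-2,2-dimethylchroman-6-carboxylate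
Conditions: NaH, BnBr, Bu4NI (cat.), DMF, 0 °C to rt
Reagents that add atoms: benzyl bromide, BrCc1ccccc1
Why: Williamson etherification through the sodium alkoxide breaks the O–H and not the C3–O bond, so the configuration is kept, and the aryl methyl ester has no α-hydrogen for the base to remove.

Step 6
Reactants: 10 methyl (3R)-3-(benzyloxy)-2,2-dimethylchroman-6-carboxylate
Product: 11 (3R)-3-(benzyloxy)-2,2-dimethylchroman-6-carboxylic acid
Conditions: LiOH, THF/MeOH/H2O, 40 °C; then 1 M HCl
Reagents that add atoms: lithium hydroxide, [Li+].[OH-]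
Why: Saponification of an aryl methyl ester by acyl–oxygen cleavage, to which the benzyl ether and the chroman ether are inert.

Step 7
Reactants: 11 (3R)-3-(benzyloxy)-2,2-dimethylchroman-6-carboxylic acid; 12 ethyl 2-(benzyloxy)acetate
Product: 15 ethyl 2-(benzyloxy)-3-[(3R)-3-(benzyloxy)-2,2-dimethylchroman-6-yl]-3-oxopropanoate (epimers at C2), via acid chloride 13 (not isolated), via lithium ester enolate 14 (not isolated)
Conditions: (COCl)2, DMF (cat.), CH2Cl2, 0 °C to rt, evaporate; separately 12 (2.2 equiv), LiHMDS (2.1 equiv), THF, −78 °C; add 13, −78 °C; then 1 M HCl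
Reagents that add atoms: none
Why: Crossed Claisen-type C-acylation of a preformed, chelated lithium glycolate enolate by an aroyl chloride at low temperature, with a second equivalent of enolate to take up the acidic proton of the product; the new α-centre is labile and is left as a mixture because it becomes sp2 in step 8.

Step 8
Reactants: 15 ethyl 2-(benzyloxy)-3-[(3R)-3-(benzyloxy)-2,2-dimethylchroman-6-yl]-3-oxopropanoate; 16 phloroglucinol
Product: 20 3-(benzyloxy)-2-[(3R)-3-(benzyloxy)-2,2-dimethylchroman-6-yl]-5,7-dihydroxy-4H-chromen-4-one, via acylketene 17 (not isolated), via C-acylphloroglucinol diketone 18 (not isolated), via cyclic hemiketal 19 (not isolated)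
Conditions: anhydrous 16 (3 equiv), neat melt (or Ph2O), N2 stream, 240 °C, no acid or base
Reagents that add atoms: none
Why: On heating without acid, 15 should lose ethanol to acylketene 17, which acylates one of the three equivalent CH carbons of phloroglucinol (directly, or by O-acylation and acyl shift) to give diketone 18 and so forms C4–C4a. The hydroxyl ortho to the new acyl group then adds to the aryl ketone in a 6-exo-trig closure to hemiketal 19, and loss of water across C2–C3 completes O1–C2 and the aromatic pyranone. The closest known reaction type is the Mentzer thermal pyrone synthesis of 5,7-dihydroxyflavones and 3-alkoxyflavones from phloroglucinol and aroylacetates. No stereocentre is formed: the labile α-carbon of 15 becomes C3 of the chromone and the remote 3R ether centre takes no part. The step needs the chromone and not the coumarin, and one annulation only: the first is secured by leaving out acid, so that the ester carbon (as the ketene) and not the ketone is the C-electrophile, the second by the excess of phloroglucinol and by the deactivation of the product's A ring through its conjugated, chelated C4 carbonyl.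

Step 9
Reactants: 20 3-(benzyloxy)-2-[(3R)-3-(benzyloxy)-2,2-dimethylchroman-6-yl]-5,7-dihydroxy-4H-chromen-4-one
Product: 21 3,5,7-trihydroxy-2-[(3R)-3-hydroxy-2,2-dimethylchroman-6-yl]-4H-chromen-4-one
Conditions: H2 (1 atm), 10% Pd/C, EtOAc/MeOH, rt
Reagents that add atoms: none
Why: Hydrogenolysis of benzyl ethers cleaves only the two O–CH2Ph bonds, the chroman C3–O bond is not benzylic and keeps its R configuration, and the tetrasubstituted C2=C3 bond of the chromone, part of a vinylogous ester, should not be reduced at atmospheric pressure.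

**Compound list**

1 | methyl 4-hydroxybenzoate | COC(=O)c1ccc(O)cc1 | starting material
2 | 3-chloro-3-methylbut-1-yne | CC(C)(Cl)C#C | starting material
3 | methyl 4-[(2-methylbut-3-yn-2-yl)oxy]benzoate | COC(=O)c1ccc(OC(C)(C)C#C)cc1 | intermediate
4 | methyl 3-(3-methylbuta-1,2-dien-1-yl)-4-oxocyclohexa-1,5-diene-1-carboxylate (allenyl cyclohexadienone, not isolated) | COC(=O)C1=CC(C=C=C(C)C)C(=O)C=C1 | intermediate
5 | methyl 4-hydroxy-3-(3-methylbuta-1,2-dien-1-yl)benzoate (ortho-allenylphenol, not isolated) | COC(=O)c1ccc(O)c(C=C=C(C)C)c1 | intermediate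
6 | methyl (3Z)-3-(3-methylbut-2-en-1-ylidene)-4-oxocyclohexa-1,5-diene-1-carboxylate (ortho-quinone methide, not isolated) | COC(=O)C1=C/C(=C/C=C(C)C)C(=O)C=C1 | intermediate
7 | methyl 2,2-dimethyl-2H-chromene-6-carboxylate | CC1(C)C=Cc2cc(C(=O)OC)ccc2O1 | intermediate
8 | methyl (3R,4R)-3,4-epoxy-2,2-dimethylchroman-6-carboxylate | CC1(C)Oc2ccc(C(=O)OC)cc2[C@H]3O[C@@H]13 | intermediate
9 | methyl (3R)-3-hydroxy-2,2-dimethylchroman-6-carboxylate | CC1(C)Oc2ccc(C(=O)OC)cc2C[C@H]1O | intermediate
10 | methyl (3R)-3-(benzyloxy)-2,2-dimethylchroman-6-carboxylate | CC1(C)Oc2ccc(C(=O)OC)cc2C[C@H]1OCc1ccccc1 | intermediate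
11 | (3R)-3-(benzyloxy)-2,2-dimethylchroman-6-carboxylic acid | CC1(C)Oc2ccc(C(=O)O)cc2C[C@H]1OCc1ccccc1 | intermediate
12 | ethyl 2-(benzyloxy)acetate | CCOC(=O)COCc1ccccc1 | starting material
13 | (3R)-3-(benzyloxy)-2,2-dimethylchroman-6-carbonyl chloride (not isolated) | CC1(C)Oc2ccc(C(Cl)=O)cc2C[C@H]1OCc1ccccc1 | intermediate
14 | lithium enolate of ethyl 2-(benzyloxy)acetate, enolate oxygen cis to the benzyloxy group (not isolated) | [Li+].[O-]/C(OCC)=C\OCc1ccccc1 | intermediate
15 | ethyl 2-(benzyloxy)-3-[(3R)-3-(benzyloxy)-2,2-dimethylchroman-6-yl]-3-oxopropanoate (epimers at C2) | CC1(C)Oc2ccc(C(=O)C(OCc3ccccc3)C(=O)OCC)cc2C[C@H]1OCc1ccccc1 | intermediate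
16 | phloroglucinol (benzene-1,3,5-triol) | Oc1cc(O)cc(O)c1 | starting material
17 | 2-(benzyloxy)-3-[(3R)-3-(benzyloxy)-2,2-dimethylchroman-6-yl]-3-oxoprop-1-en-1-one (acylketene, not isolated) | CC1(C)Oc2ccc(C(=O)C(OCc3ccccc3)=C=O)cc2C[C@H]1OCc1ccccc1 | intermediate
18 | 2-(benzyloxy)-1-[(3R)-3-(benzyloxy)-2,2-dimethylchroman-6-yl]-3-(2,4,6-trihydroxyphenyl)propane-1,3-dione (epimers at C2, not isolated) | CC1(C)Oc2ccc(C(=O)C(OCc3ccccc3)C(=O)c3c(O)cc(O)cc3O)cc2C[C@H]1OCc1ccccc1 | intermediate
19 | 3-(benzyloxy)-2-[(3R)-3-(benzyloxy)-2,2-dimethylchroman-6-yl]-2,5,7-trihydroxychroman-4-one (hemiketal, mixture at C2 and C3, not isolated) | CC1(C)Oc2ccc(C3(O)Oc4cc(O)cc(O)c4C(=O)C3OCc3ccccc3)cc2C[C@H]1OCc1ccccc1 | intermediate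
20 | 3-(benzyloxy)-2-[(3R)-3-(benzyloxy)-2,2-dimethylchroman-6-yl]-5,7-dihydroxy-4H-chromen-4-one | CC1(C)Oc2ccc(-c3oc4cc(O)cc(O)c4c(=O)c3OCc3ccccc3)cc2C[C@H]1OCc1ccccc1 | intermediate
21 | 3,5,7-trihydroxy-2-[(3R)-3-hydroxy-2,2-dimethylchroman-6-yl]-4H-chromen-4-one | CC1(C)Oc2ccc(-c3oc4cc(O)cc(O)c4c(=O)c3O)cc2C[C@H]1O | target

**Count**

Total steps: 9. Longest linear sequence: 9 steps (1 to 21); 2, 12 and 16 are bought.

**Steps most likely to fail**

1. Step 8. The thermal condensation may go astray in three ways: ring closure in the Pechmann sense, a second annulation on the product, or thermal loss of benzyl from the α-oxygen before the pyranone closes. The fallback is a Baker–Venkataraman sequence that sets out from acid 11 and phloroglucinol 16 and comes back to the route at target 21.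
   - Hoesch acylation of 16 with benzyloxyacetonitrile (ZnCl2, HCl, Et2O, then aqueous hydrolysis) would give 2-(benzyloxy)-1-(2,4,6-trihydroxyphenyl)ethan-1-one F1.
   - Twofold O-benzylation (BnBr, K2CO3, DMF) leaves one chelated ortho hydroxyl free and would give 2-(benzyloxy)-1-[2,4-bis(benzyloxy)-6-hydroxyphenyl]ethan-1-one F2.
   - Esterification with acid chloride 13, made from 11 as in step 7 (Et3N, DMAP cat., CH2Cl2), would give 3,5-bis(benzyloxy)-2-[2-(benzyloxy)acetyl]phenyl (3R)-3-(benzyloxy)-2,2-dimethylchroman-6-carboxylate F3.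
   - Base-induced O-to-C aroyl shift (KOH, pyridine, 50 °C) would give 2-(benzyloxy)-1-[2,4-bis(benzyloxy)-6-hydroxyphenyl]-3-[(3R)-3-(benzyloxy)-2,2-dimethylchroman-6-yl]propane-1,3-dione F4.
   - Cyclodehydration (NaOAc, AcOH, reflux) would give 3,5,7-tris(benzyloxy)-2-[(3R)-3-(benzyloxy)-2,2-dimethylchroman-6-yl]-4H-chromen-4-one F5.
   - Hydrogenolysis of all four benzyl ethers (H2, Pd/C) would then give 21.

2. Step 7. The enolate may be acylated on oxygen, the product enolate may be acylated a second time, or the glycolate enolate may self-condense on warming. The fallback sets out from acid 11 (through acid chloride 13) and comes back at keto ester 15.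
   - Chloride 13 would be condensed with potassium ethyl malonate (MgCl2, Et3N, MeCN, acidic work-up with decarboxylation) to give ethyl 3-[(3R)-3-(benzyloxy)-2,2-dimethylchroman-6-yl]-3-oxopropanoate F6.
   - Regitz diazo transfer (4-acetamidobenzenesulfonyl azide, Et3N, MeCN) would give ethyl 2-diazo-3-[(3R)-3-(benzyloxy)-2,2-dimethylchroman-6-yl]-3-oxopropanoate F7.
   - Rh2(OAc)4-catalysed O–H insertion of the derived carbenoid into benzyl alcohol (CH2Cl2) would place the benzyloxy group and give 15.

3. Step 4. On palladium the epoxide may isomerise to a chromanone or be opened by the solvent instead of being hydrogenolysed, and C–O cleavage may be slow on the acceptor-substituted arene. The fallback sets out from epoxide 8 and comes back at alcohol 9.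
   - Thiophenol (Et3N, MeOH, rt) should open 8 by SN2 attack at benzylic C4, since C3 is shielded by the gem-dimethyl group, and give the trans thioether methyl (3S,4S)-3-hydroxy-2,2-dimethyl-4-(phenylsulfanyl)chroman-6-carboxylate F8. The arrangement at C3 is unchanged; its descriptor changes only because sulfur raises the rank of C4.
   - Raney nickel (EtOH) would then remove sulfur and give 9.

**Further compounds**

F1 | step 8 | 2-(benzyloxy)-1-(2,4,6-trihydroxyphenyl)ethan-1-one | O=C(COCc1ccccc1)c1c(O)cc(O)cc1O
F2 | step 8 | 2-(benzyloxy)-1-[2,4-bis(benzyloxy)-6-hydroxyphenyl]ethan-1-one | O=C(COCc1ccccc1)c1c(O)cc(OCc2ccccc2)cc1OCc1ccccc1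
F3 | step 8 | 3,5-bis(benzyloxy)-2-[2-(benzyloxy)acetyl]phenyl (3R)-3-(benzyloxy)-2,2-dimethylchroman-6-carboxylate | CC1(C)Oc2ccc(C(=O)Oc3cc(OCc4ccccc4)cc(OCc4ccccc4)c3C(=O)COCc3ccccc3)cc2C[C@H]1OCc1ccccc1
F4 | step 8 | 2-(benzyloxy)-1-[2,4-bis(benzyloxy)-6-hydroxyphenyl]-3-[(3R)-3-(benzyloxy)-2,2-dimethylchroman-6-yl]propane-1,3-dione (epimers at C2) | CC1(C)Oc2ccc(C(=O)C(OCc3ccccc3)C(=O)c3c(O)cc(OCc4ccccc4)cc3OCc3ccccc3)cc2C[C@H]1OCc1ccccc1
F5 | step 8 | 3,5,7-tris(benzyloxy)-2-[(3R)-3-(benzyloxy)-2,2-dimethylchroman-6-yl]-4H-chromen-4-one | CC1(C)Oc2ccc(-c3oc4cc(OCc5ccccc5)cc(OCc5ccccc5)c4c(=O)c3OCc3ccccc3)cc2C[C@H]1OCc1ccccc1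
F6 | step 7 | ethyl 3-[(3R)-3-(benzyloxy)-2,2-dimethylchroman-6-yl]-3-oxopropanoate | CC1(C)Oc2ccc(C(=O)CC(=O)OCC)cc2C[C@H]1OCc1ccccc1
F7 | step 7 | ethyl 2-diazo-3-[(3R)-3-(benzyloxy)-2,2-dimethylchroman-6-yl]-3-oxopropanoate | CC1(C)Oc2ccc(C(=O)C(=[N+]=[N-])C(=O)OCC)cc2C[C@H]1OCc1ccccc1
F8 | step 4 | methyl (3S,4S)-3-hydroxy-2,2-dimethyl-4-(phenylsulfanyl)chroman-6-carboxylate | CC1(C)Oc2ccc(C(=O)OC)cc2[C@H](Sc3ccccc3)[C@H]1O
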